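Suaveolindole is simplified by an extra bond from C13 (the CH2 between quaternary C5 and the indole) to C10 (the carboxyl carbon of the chain on C6). The ring so formed (C5, C6, C8, C9, C10, C13) is a 2-methylcyclohexane-1,3-dione whose C5 is prochiral between two carbonyls, C6 and C13. The key step exploits exactly this: an amino-acid-catalysed aldol condensation of triketone 3, a dione carrying the (R)-4-oxopentan-2-yl chain on C5, closes ring A (C1–C6) onto C6 only, so quaternary C5 is set against C4 in one operation. The temporary ring then directs the trans reduction at C6 and is opened by ozonolysis.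

Key step: step 2

Atom labels (target): ring A = C1 (=C7Me2), C2, C3, C4 (H, C11H3), C5 (C12H3, C13H2–indole), C6 (H, chain C8–C9–C10O2H).
Assumption: in step 1 the quinine-derived primary amine is taken to give the R adduct; if the sense is opposite, the quinidine-derived pseudoenantiomer is used.
Remark: 19 is a catalogue compound.

Step 1
Reactants: 1 2-methylcyclohexane-1,3-dione; 2 (E)-pent-3-en-2-one
Product: 3 2-methyl-2-[(2R)-4-oxopentan-2-yl]cyclohexane-1,3-dione
Conditions: 9-amino-9-deoxy-epi-quinine (20 mol %), CF3CO2H (40 mol %), THF, 30 °C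
Reagents that add atoms: none
Why: Iminium-ion activation of the enone by the cinchona primary amine (organocatalytic Michael addition of a cyclic 1,3-dicarbonyl) should let the dione enol add to one face of the (E)-iminium ion, which sets C4, while the dione carbon stays prochiral.

Step 2
Reactants: 3 2-methyl-2-[(2R)-4-oxopentan-2-yl]cyclohexane-1,3-dione
Product: 5 (4R,4aR)-4,4a-dimethyl-4,4a,7,8-tetrahydronaphthalene-2,5(3H,6H)-dione, via cis-fused aldol ketol 4 (not isolated)
Conditions: D-phenylalanine (1.0 equiv), (1R)-(–)-10-camphorsulfonic acid (0.5 equiv), DMF, 30 → 70 °C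
Reagents that add atoms: none
Why: D-Phenylalanine condenses with the side-chain methyl ketone to the less substituted enamine (C1=C2–N), whose C1 adds to ring carbonyl C6 while the amino-acid carboxyl activates that carbonyl, and acid-promoted dehydration of ketol 4 with iminium hydrolysis gives the C1=C6 enone (Hajos–Parrish–Eder–Sauer–Wiechert reaction in its primary-amino-acid/sulfonic-acid form for hindered triketones). Ring A closes by a 6-(enolendo)-exo-trig aldol addition. C5 becomes stereogenic because only one of the two diastereotopic carbonyls (C6, not C13) is attacked, and this choice should be dictated by the amino acid: the D-series gives the 4aR sense, mirror image of the 4aS sense obtained with L-amino acids in the parent triketone. The selectivity needed is carbonyl discrimination with C4 left untouched; the (4R)-methyl can sit pseudo-equatorial in the chair-like transition state that leads to the 4,4a-trans isomer, so catalyst and substrate preferences should reinforce each other. The C6 carbinol centre of 4 is transient and is erased on dehydration.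

Step 3
Reactants: 5 (4R,4aR)-4,4a-dimethyl-4,4a,7,8-tetrahydronaphthalene-2,5(3H,6H)-dione
Product: 6 (4R,4aR,5R)-5-hydroxy-4,4a-dimethyl-4,4a,5,6,7,8-hexahydronaphthalen-2(3H)-one
Conditions: NaBH4 (0.3 equiv), EtOH, –10 °C
Reagents that add atoms: none
Why: Chemoselective borohydride reduction, since the saturated C13 ketone is far more electrophilic than the vinylogous enone carbonyl (as in the Wieland–Miescher ketone), with hydride entering anti to the angular methyl so that the hydroxyl is cis to it; this centre is removed in step 4.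

Step 4
Reactants: 6 (4R,4aR,5R)-5-hydroxy-4,4a-dimethyl-4,4a,5,6,7,8-hexahydronaphthalen-2(3H)-one
Product: 7 (4R,4aS)-4,4a-dimethyl-4,4a,7,8-tetrahydronaphthalen-2(3H)-one
Conditions: Burgess reagent (1.5 equiv), toluene, 50 → 80 °C
Reagents that add atoms: none
Why: Burgess dehydration, in which the sulfamate ester at C13–O undergoes thermal syn-elimination toward C10, the only β-carbon bearing hydrogen (C5 is quaternary), under neutral conditions that avoid a C13 alkoxide (vinylogous retro-aldol) and leave the enone untouched.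

Step 5
Reactants: 7 (4R,4aS)-4,4a-dimethyl-4,4a,7,8-tetrahydronaphthalen-2(3H)-one
Product: 9 (1S,4R,4aS,8aR)-1-(2-hydroxypropan-2-yl)-4,4a-dimethyl-3,4,4a,7,8,8a-hexahydronaphthalen-2(1H)-one, via lithium enolate 8 (not isolated)
Conditions: Li (2.2 equiv), t-BuOH (1.0 equiv), NH3(l)/THF, –78 °C; isoprene; NH3 evaporated; ZnCl2 (1.0 equiv), THF, –20 °C; acetone (5 equiv); aq NH4Cl
Reagents that add atoms: acetone, CC(C)=O
Why: Dissolving-metal enone reduction with Stork-type trapping of the regiodefined enolate, in which axial protonation of the C6 carbanion anti to the angular methyl should give the trans ring fusion (isolated C13=C10 is inert) and the C1–C2 enolate 8, as its zinc aldolate, adds to acetone at C1 to place the side chain equatorial; the C1 centre is erased in step 9.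

Step 6
Reactants: 9 (1S,4R,4aS,8aR)-1-(2-hydroxypropan-2-yl)-4,4a-dimethyl-3,4,4a,7,8,8a-hexahydronaphthalen-2(1H)-one
Product: 10 (1R,2R,3S,6R)-3-(2-hydroxypropan-2-yl)-1,6-dimethyl-4-oxo-2-(3-oxopropyl)cyclohexane-1-carbaldehyde
Conditions: O3, CH2Cl2, –78 °C; PPh3, –78 °C → rt
Reagents that add atoms: ozone, [O-][O+]=O
Why: Ozonolysis with reductive work-up cleaves the only C=C (cis-disubstituted C13=C10) and so opens the temporary ring, the ketone and tertiary alcohol being inert to ozone; the crude dialdehyde is used at once.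

Step 7
Reactants: 10 (1R,2R,3S,6R)-3-(2-hydroxypropan-2-yl)-1,6-dimethyl-4-oxo-2-(3-oxopropyl)cyclohexane-1-carbaldehyde
Product: 11 (1R,2R,3S,6R)-2-(2-carboxyethyl)-3-(2-hydroxypropan-2-yl)-1,6-dimethyl-4-oxocyclohexane-1-carboxylic acid
Conditions: NaClO2, NaH2PO4, 2-methyl-2-butene, t-BuOH/H2O, 0 °C → rt
Reagents that add atoms: sodium chlorite, [Na+].[O-]Cl=O
Why: Pinnick oxidation takes both aldehydes, including the α-quaternary one, to acids under buffered conditions that spare the β-hydroxy ketone, and no C=C is present yet to suffer from hypochlorite.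

Step 8
Reactants: 11 (1R,2R,3S,6R)-2-(2-carboxyethyl)-3-(2-hydroxypropan-2-yl)-1,6-dimethyl-4-oxocyclohexane-1-carboxylic acid
Product: 12 (1R,2R,3S,6R)-3-(2-hydroxypropan-2-yl)-2-(3-methoxy-3-oxopropyl)-1,6-dimethyl-4-oxocyclohexane-1-carboxylic acid
Conditions: HCl (0.1 M in MeOH), 0 °C → rt
Reagents that add atoms: methanol, CO
Why: Fischer esterification depends on access to the tetrahedral intermediate, so the unhindered C10 acid should be esterified while the C13 acid on fully substituted C5 is left, and any early loss of water from the aldol unit converges in step 9.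

Step 9
Reactants: 12 (1R,2R,3S,6R)-3-(2-hydroxypropan-2-yl)-2-(3-methoxy-3-oxopropyl)-1,6-dimethyl-4-oxocyclohexane-1-carboxylic acid
Product: 13 (1R,2R,6R)-2-(3-methoxy-3-oxopropyl)-1,6-dimethyl-4-oxo-3-(propan-2-ylidene)cyclohexane-1-carboxylic acid
Conditions: TsOH·H2O (10 mol %), toluene, 60 °C; then DBU (3 equiv), rt; aq citric acid
Reagents that add atoms: none
Why: Acid-catalysed aldol dehydration of the tertiary β-hydroxy ketone gives the conjugated tetrasubstituted C1=C7 enone (regiochemistry fixed by conjugation, and feasible now that the ring is open and the C6 chain can turn axial to escape allylic strain), and the DBU finish returns any β-acyloxy ketone formed by capture of C7 by the C13 acid to the same enone by E1cB elimination.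

Step 10
Reactants: 13 (1R,2R,6R)-2-(3-methoxy-3-oxopropyl)-1,6-dimethyl-4-oxo-3-(propan-2-ylidene)cyclohexane-1-carboxylic acid
Product: 14 (1R,2R,6R)-2-(3-methoxy-3-oxopropyl)-1,6-dimethyl-3-(propan-2-ylidene)-4-[(trifluoromethanesulfonyl)oxy]cyclohex-4-ene-1-carboxylic acid
Conditions: LDA (2.2 equiv), THF, –78 °C; PhNTf2 (1.1 equiv), –78 → 0 °C; dilute HCl work-up
Reagents that add atoms: N-phenylbis(trifluoromethanesulfonimide), O=S(=O)(N(c1ccccc1)S(=O)(=O)C(F)(F)F)C(F)(F)F
Why: After carboxylate formation, kinetic α′-deprotonation at C3 of the cross-conjugated enone (as in the 2-alkylation of pulegone) and O-triflation of the enolate give the dienyl triflate, the less acidic ester α-CH2 being left alone at –78 °C.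

Step 11
Reactants: 14 (1R,2R,6R)-2-(3-methoxy-3-oxopropyl)-1,6-dimethyl-3-(propan-2-ylidene)-4-[(trifluoromethanesulfonyl)oxy]cyclohex-4-ene-1-carboxylic acid
Product: 15 (1R,2R,6R)-2-(3-methoxy-3-oxopropyl)-1,6-dimethyl-3-(propan-2-ylidene)cyclohex-4-ene-1-carboxylic acid
Conditions: Pd(OAc)2 (5 mol %), PPh3 (10 mol %), HCO2H (3 equiv), Bu3N (5 equiv), DMF, 60 °C
Reagents that add atoms: none
Why: Palladium-catalysed formate reduction of the enol triflate (oxidative addition, formate decarboxylation, C–H reductive elimination) replaces OTf by H and so removes the C2 oxygen without allylic intermediates that could move C1=C7.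

Step 12
Reactants: 15 (1R,2R,6R)-2-(3-methoxy-3-oxopropyl)-1,6-dimethyl-3-(propan-2-ylidene)cyclohex-4-ene-1-carboxylic acid
Product: 16 (1R,2R,6R)-2-(3-methoxy-3-oxopropyl)-1,6-dimethyl-3-(propan-2-ylidene)cyclohexane-1-carboxylic acid
Conditions: 2-nitrobenzenesulfonylhydrazide (excess), Et3N, CH2Cl2, rt
Reagents that add atoms: none
Why: Diimide reduction delivers H2 concertedly to the unhindered cis-disubstituted C2=C3 bond only, the tetrasubstituted C1=C7 bond being orders of magnitude less reactive, so C2 ends as CH2 with the isopropylidene in place and without acid or metal hydride.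

Step 13
Reactants: 16 (1R,2R,6R)-2-(3-methoxy-3-oxopropyl)-1,6-dimethyl-3-(propan-2-ylidene)cyclohexane-1-carboxylic acid
Product: 18 methyl 3-[(1R,2R,3R)-2-formyl-2,3-dimethyl-6-(propan-2-ylidene)cyclohexyl]propanoate, via acid chloride 17 (not isolated)
Conditions: 1-chloro-N,N,2-trimethylprop-1-en-1-amine (Ghosez reagent), CH2Cl2, 0 °C → rt; then LiAlH(O-t-Bu)3 (1.2 equiv), THF, –78 °C
Reagents that add atoms: none
Why: Neutral conversion of the hindered acid into its chloride (no HCl that could add to C1=C7 or induce lactonisation) and partial reduction of the acid chloride with the hindered alkoxyaluminium hydride, which stops at the aldehyde and does not touch the methyl ester.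

Step 14
Reactants: 18 methyl 3-[(1R,2R,3R)-2-formyl-2,3-dimethyl-6-(propan-2-ylidene)cyclohexyl]propanoate; 19 3-bromo-1-[tri(propan-2-yl)silyl]-1H-indole
Product: 21 methyl 3-[(1R,2R,3R)-2-{hydroxy[1-(triisopropylsilyl)-1H-indol-3-yl]methyl}-2,3-dimethyl-6-(propan-2-ylidene)cyclohexyl]propanoate, via 3-lithio-1-(triisopropylsilyl)indole 20 (not isolated)
Conditions: 19 (1.3 equiv), t-BuLi (2.6 equiv), THF, –78 °C; then 18, –78 °C; aq NH4Cl
Reagents that add atoms: none
Why: Bromine–lithium exchange gives the 3-lithioindole, held at C3 by the bulky N-silyl group, and its 1,2-addition to the neopentyl aldehyde at –78 °C should outrun attack on the methyl ester; the new carbinol centre (both epimers) is removed in step 15.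

Step 15
Reactants: 21 methyl 3-[(1R,2R,3R)-2-{hydroxy[1-(triisopropylsilyl)-1H-indol-3-yl]methyl}-2,3-dimethyl-6-(propan-2-ylidene)cyclohexyl]propanoate
Product: 22 methyl 3-[(1S,2R,3R)-2,3-dimethyl-6-(propan-2-ylidene)-2-{[1-(triisopropylsilyl)-1H-indol-3-yl]methyl}cyclohexyl]propanoate
Conditions: Et3SiH (6 equiv), CF3CO2H (3 equiv), CH2Cl2, –40 → –10 °C
Reagents that add atoms: none
Why: Ionic hydrogenation, in which the indol-3-yl carbinol ionises at low temperature to the stabilised 3-alkylideneindoleninium ion that the silane reduces to CH2, while the alkene is not protonated under these conditions and its attack on the cation would need a bridgehead cation or a four-membered ring.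

Step 16
Reactants: 22 methyl 3-[(1S,2R,3R)-2,3-dimethyl-6-(propan-2-ylidene)-2-{[1-(triisopropylsilyl)-1H-indol-3-yl]methyl}cyclohexyl]propanoate
Product: 24 3-[(1S,2R,3R)-2-(1H-indol-3-ylmethyl)-2,3-dimethyl-6-(propan-2-ylidene)cyclohexyl]propanoic acid (suaveolindole), via N-unprotected methyl ester 23 (not isolated)
Conditions: TBAF (1.5 equiv), THF, 0 °C → rt; then LiOH, THF/MeOH/H2O, 40 °C; AcOH to pH 5
Reagents that add atoms: lithium hydroxide, [Li+].[OH-]
Why: Fluoride cleaves the N–Si bond and hydroxide saponifies the unhindered methyl ester, with acidification only to pH 5 so that the free acid is not exposed to conditions that could lactonise it onto C1=C7.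

Compound list
1 | 2-methylcyclohexane-1,3-dione | CC1C(=O)CCCC1=O | starting material
2 | (E)-pent-3-en-2-one | C/C=C/C(C)=O | starting material
3 | 2-methyl-2-[(2R)-4-oxopentan-2-yl]cyclohexane-1,3-dione | CC(=O)C[C@@H](C)C1(C)C(=O)CCCC1=O | intermediate
4 | (4R,4aR,8aR)-8a-hydroxy-4,4a-dimethyloctahydronaphthalene-2,5-dione, cis-fused ketol with 8a-OH cis to 4a-CH3 (formed in situ) | O=C1C[C@@H](C)[C@@]2(C)C(=O)CCC[C@@]2(O)C1 | intermediate
5 | (4R,4aR)-4,4a-dimethyl-4,4a,7,8-tetrahydronaphthalene-2,5(3H,6H)-dione (methyl groups trans) | O=C1C[C@@H](C)[C@@]2(C)C(=O)CCCC2=C1 | intermediate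
6 | (4R,4aR,5R)-5-hydroxy-4,4a-dimethyl-4,4a,5,6,7,8-hexahydronaphthalen-2(3H)-one (5-OH cis to 4a-CH3) | O=C1C[C@@H](C)[C@@]2(C)[C@H](O)CCCC2=C1 | intermediate
7 | (4R,4aS)-4,4a-dimethyl-4,4a,7,8-tetrahydronaphthalen-2(3H)-one (C5=C6 and C1=C8a double bonds) | O=C1C[C@@H](C)[C@@]2(C)C=CCCC2=C1 | intermediate
8 | lithium (4R,4aS,8aR)-4,4a-dimethyl-3,4,4a,7,8,8a-hexahydronaphthalen-2-olate, trans-fused C1=C2 enolate (formed in situ) | [Li+].[O-]C1=C[C@H]2CCC=C[C@]2(C)[C@H](C)C1 | intermediate
9 | (1S,4R,4aS,8aR)-1-(2-hydroxypropan-2-yl)-4,4a-dimethyl-3,4,4a,7,8,8a-hexahydronaphthalen-2(1H)-one (trans-fused; side chain at C1 equatorial, cis to H-8a) | CC(C)(O)[C@H]1C(=O)C[C@@H](C)[C@@]2(C)C=CCC[C@H]12 | intermediate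
10 | (1R,2R,3S,6R)-3-(2-hydroxypropan-2-yl)-1,6-dimethyl-4-oxo-2-(3-oxopropyl)cyclohexane-1-carbaldehyde | CC(C)(O)[C@H]1C(=O)C[C@@H](C)[C@@](C)(C=O)[C@@H]1CCC=O | intermediate
11 | (1R,2R,3S,6R)-2-(2-carboxyethyl)-3-(2-hydroxypropan-2-yl)-1,6-dimethyl-4-oxocyclohexane-1-carboxylic acid | CC(C)(O)[C@H]1C(=O)C[C@@H](C)[C@@](C)(C(=O)O)[C@@H]1CCC(=O)O | intermediate
12 | (1R,2R,3S,6R)-3-(2-hydroxypropan-2-yl)-2-(3-methoxy-3-oxopropyl)-1,6-dimethyl-4-oxocyclohexane-1-carboxylic acid | CC(C)(O)[C@H]1C(=O)C[C@@H](C)[C@@](C)(C(=O)O)[C@@H]1CCC(=O)OC | intermediate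
13 | (1R,2R,6R)-2-(3-methoxy-3-oxopropyl)-1,6-dimethyl-4-oxo-3-(propan-2-ylidene)cyclohexane-1-carboxylic acid | CC(C)=C1C(=O)C[C@@H](C)[C@@](C)(C(=O)O)[C@@H]1CCC(=O)OC | intermediate
14 | (1R,2R,6R)-2-(3-methoxy-3-oxopropyl)-1,6-dimethyl-3-(propan-2-ylidene)-4-[(trifluoromethanesulfonyl)oxy]cyclohex-4-ene-1-carboxylic acid | CC(C)=C1C(OS(=O)(=O)C(F)(F)F)=C[C@@H](C)[C@@](C)(C(=O)O)[C@@H]1CCC(=O)OC | intermediate
15 | (1R,2R,6R)-2-(3-methoxy-3-oxopropyl)-1,6-dimethyl-3-(propan-2-ylidene)cyclohex-4-ene-1-carboxylic acid | CC(C)=C1C=C[C@@H](C)[C@@](C)(C(=O)O)[C@@H]1CCC(=O)OC | intermediate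
16 | (1R,2R,6R)-2-(3-methoxy-3-oxopropyl)-1,6-dimethyl-3-(propan-2-ylidene)cyclohexane-1-carboxylic acid | CC(C)=C1CC[C@@H](C)[C@@](C)(C(=O)O)[C@@H]1CCC(=O)OC | intermediate
17 | methyl 3-[(1R,2R,3R)-2-(chlorocarbonyl)-2,3-dimethyl-6-(propan-2-ylidene)cyclohexyl]propanoate (formed in situ) | CC(C)=C1CC[C@@H](C)[C@@](C)(C(=O)Cl)[C@@H]1CCC(=O)OC | intermediate
18 | methyl 3-[(1R,2R,3R)-2-formyl-2,3-dimethyl-6-(propan-2-ylidene)cyclohexyl]propanoate | CC(C)=C1CC[C@@H](C)[C@@](C)(C=O)[C@@H]1CCC(=O)OC | intermediate
19 | 3-bromo-1-[tri(propan-2-yl)silyl]-1H-indole | CC(C)[Si](C(C)C)(C(C)C)n1cc(Br)c2ccccc21 | starting material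
20 | 3-lithio-1-[tri(propan-2-yl)silyl]-1H-indole (formed in situ) | CC(C)[Si](C(C)C)(C(C)C)n1cc([Li])c2ccccc21 | intermediate
21 | methyl 3-[(1R,2R,3R)-2-{hydroxy[1-(triisopropylsilyl)-1H-indol-3-yl]methyl}-2,3-dimethyl-6-(propan-2-ylidene)cyclohexyl]propanoate (both carbinol epimers) | CC(C)=C1CC[C@@H](C)[C@@](C)(C(O)c2cn([Si](C(C)C)(C(C)C)C(C)C)c3ccccc23)[C@@H]1CCC(=O)OC | intermediate
22 | methyl 3-[(1S,2R,3R)-2,3-dimethyl-6-(propan-2-ylidene)-2-{[1-(triisopropylsilyl)-1H-indol-3-yl]methyl}cyclohexyl]propanoate | CC(C)=C1CC[C@@H](C)[C@@](C)(Cc2cn([Si](C(C)C)(C(C)C)C(C)C)c3ccccc23)[C@@H]1CCC(=O)OC | intermediate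
23 | methyl 3-[(1S,2R,3R)-2-(1H-indol-3-ylmethyl)-2,3-dimethyl-6-(propan-2-ylidene)cyclohexyl]propanoate (formed in situ) | CC(C)=C1CC[C@@H](C)[C@@](C)(Cc2c[nH]c3ccccc23)[C@@H]1CCC(=O)OC | intermediate
24 | 3-[(1S,2R,3R)-2-(1H-indol-3-ylmethyl)-2,3-dimethyl-6-(propan-2-ylidene)cyclohexyl]propanoic acid (suaveolindole) | CC(C)=C1CC[C@@H](C)[C@@](C)(Cc2c[nH]c3ccccc23)[C@@H]1CCC(=O)O | target

Total step count: 16. Longest linear sequence: 16 steps (1 + 2 → 24); 19 enters as a purchased reagent in step 14.

Steps most likely to fail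

Step 1. The hindered, poorly soluble dione may add only slowly to the β-substituted iminium ion, facial control may be incomplete, and the adduct may revert by retro-Michael reaction. The fallback sets out from 1 and 2: the addition is run without chiral control (Et3N, EtOAc, 70 °C) to give racemic 2-methyl-2-(4-oxopentan-2-yl)cyclohexane-1,3-dione F1. F1 is then cyclised under the step 2 conditions, where catalyst control over C5 should turn the two enantiomers into diastereomers: the 4R half gives 5, and the 4S half gives the cis-dimethyl dione (4S,4aR)-4,4a-dimethyl-4,4a,7,8-tetrahydronaphthalene-2,5(3H,6H)-dione F2, which is removed by chromatography or crystallisation. The route is rejoined at 5.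

Step 2. Discrimination between the two ring carbonyls may be poor if the catalyst and the C4 centre oppose each other, and C4 may erode by retro-Michael/Michael equilibration under the warm amine–acid conditions. The fallback sets out from 3 and replaces catalyst control by substrate control plus separation: an achiral enamine aldol condensation (pyrrolidine, AcOH, EtOAc, rt) should give 5 together with its C5 epimer, the cis-dimethyl dione (4R,4aS)-4,4a-dimethyl-4,4a,7,8-tetrahydronaphthalene-2,5(3H,6H)-dione F3. Because C4 was fixed in step 1, both are single enantiomers and are separated as diastereomers. The route is rejoined at 5.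

Step 5. Protonation at C6 may suffer in facial selectivity from the syn C4 methyl, the enolate may take a proton from acetone instead of adding, and the aldolate may revert on warming. The fallback sets out from 7 and separates reduction from C–C bond formation: after the Li/NH3 reduction the enolate is silylated (TMSCl, Et3N, –78 °C) and isolated as trimethyl{[(4R,4aS,8aR)-4,4a-dimethyl-3,4,4a,7,8,8a-hexahydronaphthalen-2-yl]oxy}silane F4. A Mukaiyama aldol addition of F4 to acetone (TiCl4, CH2Cl2, –78 °C), which does not pass through a basic aldolate, should then give 9, where the route is rejoined.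

Further compounds
F1 | step 1 | racemic 2-methyl-2-(4-oxopentan-2-yl)cyclohexane-1,3-dione | CC(=O)CC(C)C1(C)C(=O)CCCC1=O
F2 | step 1 | (4S,4aR)-4,4a-dimethyl-4,4a,7,8-tetrahydronaphthalene-2,5(3H,6H)-dione | O=C1C[C@H](C)[C@@]2(C)C(=O)CCCC2=C1
F3 | step 2 | (4R,4aS)-4,4a-dimethyl-4,4a,7,8-tetrahydronaphthalene-2,5(3H,6H)-dione | O=C1C[C@@H](C)[C@]2(C)C(=O)CCCC2=C1
F4 | step 5 | trimethyl{[(4R,4aS,8aR)-4,4a-dimethyl-3,4,4a,7,8,8a-hexahydronaphthalen-2-yl]oxy}silane | C[Si](C)(C)OC1=C[C@H]2CCC=C[C@]2(C)[C@H](C)C1
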